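## Retrosynthetic overview

1. The target is a furan ring (O1, C2–C5) with CH2CO2H on C2 and an unbranched C16 chain (C1'–C16', C1' on C5). The furan is the only ring and arrives ready-made in furfural, so no ring is formed in the route.
2. Key disconnection: C7'–C8' in the middle of the chain. It is made by a reductive Ni-electrocatalytic doubly decarboxylative coupling of two free acids, decanoic acid (C8'–C16' plus CO2) and 8-[5-(2-methoxy-2-oxoethyl)furan-2-yl]octanoic acid (C1'–C7' plus CO2).
3. Enabling feature: C7' and C8' are plain CH2 carbons in an unbranched, unfunctionalised polymethylene run with no stereocentre, so each maps onto the α-carbon of a fatty-acid carboxyl group. The furan ring sits six CH2 groups (C1'–C6') from C7', and the carboxyl on the C2 side chain stays silent as a methyl ester.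
4. The cathodic mode (sacrificial Mg anode) is chosen because the electron-rich 2,5-dialkylfuran ring would be oxidised at the anode potential of a classical Kolbe electrolysis.
5. The furan acid comes from furfural by Wittig olefination with a C7 carboxy ylide, alkene hydrogenation, and radical C–H alkylation of the free furan α-position with •CH2CO2Me. Saponification ends the route.

Key step: step 5

Remark: the target has no stereocentre and no stereogenic double bond, so it is achiral and the question of a single enantiomer does not arise.

## Route

Step 1
Reactants: 1 furfural (furan-2-carbaldehyde); 2 (6-carboxyhexyl)triphenylphosphonium bromide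
Product: 4 (Z)-8-(furan-2-yl)oct-7-enoic acid, via ylide sodium 7-(triphenylphosphoranylidene)heptanoate 3 (not isolated)
Conditions: 2, NaHMDS (2.2 equiv), THF, 0 °C; then 1, −78 °C to rt; aq. HCl work-up
Reagents that add atoms: sodium bis(trimethylsilyl)amide, [Na+].C[Si](C)(C)[N-][Si](C)(C)C (supplies only the sodium ion of 3; nothing stays in 4)
Why: Wittig olefination of a non-enolisable aldehyde with a non-stabilised carboxylate ylide should give mainly the Z-alkene, whose geometry is erased in step 2.

Step 2
Reactants: 4 (Z)-8-(furan-2-yl)oct-7-enoic acid
Product: 5 8-(furan-2-yl)octanoic acid
Conditions: H2 (1 atm), 5% Pd/C, EtOAc, rt, stopped after one equivalent of H2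
Reagents that add atoms: none
Why: In this catalytic hydrogenation the disubstituted side-chain alkene should be saturated much faster on Pd/C at 1 atm than the aromatic furan ring.

Step 3
Reactants: 6 methyl bromoacetate; 7 potassium O-ethyl dithiocarbonate (potassium ethyl xanthate)
Product: 8 methyl 2-[(ethoxycarbonothioyl)sulfanyl]acetate
Conditions: acetone, 0 °C to rt
Reagents that add atoms: none
Why: This is an SN2 displacement of an activated primary bromide by the soft sulfur of the xanthate anion.

Step 4
Reactants: 5 8-(furan-2-yl)octanoic acid; 8 methyl 2-[(ethoxycarbonothioyl)sulfanyl]acetate
Product: 9 8-[5-(2-methoxy-2-oxoethyl)furan-2-yl]octanoic acid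
Conditions: 8 (1.5 equiv), dilauroyl peroxide (1.3 equiv, in portions), ClCH2CH2Cl, reflux, Ar
Reagents that add atoms: none
Why: In this xanthate-transfer oxidative homolytic aromatic substitution the electrophilic •CH2CO2Me radical adds to the only free α-position of the electron-rich 2-alkylfuran, the peroxide oxidises the oxygen-stabilised allylic adduct radical to the cation, loss of H+ rearomatises the ring, and the neutral medium leaves the free acid untouched.

Step 5
Reactants: 9 8-[5-(2-methoxy-2-oxoethyl)furan-2-yl]octanoic acid; 10 decanoic acid
Product: 13 methyl 2-(5-hexadecylfuran-2-yl)acetate, via furan-octanoate NHPI ester 11 (not isolated), via decanoate NHPI ester 12 (not isolated)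
Conditions: 9 (1 equiv), 10 (3 equiv), N-hydroxyphthalimide (4 equiv), DIC (4 equiv), cat. DMAP, CH2Cl2, rt; evaporate; then NiCl2·6H2O (20 mol %), 2,2':6',2''-terpyridine (20 mol %), AgNO3 (0.3 equiv), NaI, DMF, Mg(+)|RVC(−), undivided cell, constant current (about 2.5 F per mol of active ester), rt; aq. HCl work-up
Reagents that add atoms: N-hydroxyphthalimide, ON1C(=O)c2ccccc2C1=O (its atoms stand only in 11 and 12; nothing stays in 13)
Why: This is a Ni-electrocatalytic doubly decarboxylative C(sp3)–C(sp3) cross-coupling, the reductive counterpart of a mixed Kolbe electrolysis: DIC and N-hydroxyphthalimide turn both acids into the redox-active esters 11 and 12, cathodically generated low-valent Ni(terpyridine) transfers one electron to each phthalimide unit, N–O cleavage and loss of CO2 release the primary 7-(furyl)heptyl and nonyl radicals, and their successive capture at nickel followed by reductive elimination from a dialkylnickel species forms the C7'–C8' bond. The closest known reaction type is this same coupling of two primary alkyl N-hydroxyphthalimide esters, made in the flask, at a silver-modified carbon cathode against a sacrificial magnesium anode. The step closes no ring and creates no stereocentre. Selectivity between the two carboxyl groups of the furan half is secured because only the free octanoic acid can be activated, while the side-chain carboxyl on C2 is a methyl ester that is inert at the working cathode potential. The furan ring should survive because the anode process is magnesium dissolution, far below the oxidation potential of a 2,5-dialkylfuran, because nucleophilic primary alkyl radicals are polarity-mismatched with the electron-rich ring, and because closure of C7' onto C5 or C4 would need an eight- or nine-membered transition state. Cross- versus homo-coupling of two primary partners is only statistical, so cheap 10 is used in threefold excess, and the hydrocarbon, monoester and diester products should differ enough in polarity for simple chromatography.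

Step 6
Reactants: 13 methyl 2-(5-hexadecylfuran-2-yl)acetate
Product: 14 2-(5-hexadecylfuran-2-yl)acetic acid (target)
Conditions: LiOH·H2O (3 equiv), THF/MeOH/H2O, rt; then cold 1 M HCl to pH 3
Reagents that add atoms: lithium hydroxide, [Li+].[OH-]
Why: Ester saponification (acyl-oxygen cleavage) at room temperature with a brief cold acidification should spare the acid-sensitive furan and avoid decarboxylation of the furylacetic acid.

## Compound list

1 | furfural (furan-2-carbaldehyde) | O=Cc1ccco1 | starting material
2 | (6-carboxyhexyl)triphenylphosphonium bromide | [Br-].OC(=O)CCCCCC[P+](c1ccccc1)(c1ccccc1)c1ccccc1 | starting material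
3 | sodium 7-(triphenylphosphoranylidene)heptanoate (ylide, not isolated) | [Na+].[O-]C(=O)CCCCC[CH-][P+](c1ccccc1)(c1ccccc1)c1ccccc1 | intermediate
4 | (Z)-8-(furan-2-yl)oct-7-enoic acid | OC(=O)CCCCC/C=C\c1ccco1 | intermediate
5 | 8-(furan-2-yl)octanoic acid | OC(=O)CCCCCCCc1ccco1 | intermediate
6 | methyl bromoacetate | COC(=O)CBr | starting material
7 | potassium O-ethyl dithiocarbonate | [K+].CCOC(=S)[S-] | starting material
8 | methyl 2-[(ethoxycarbonothioyl)sulfanyl]acetate | CCOC(=S)SCC(=O)OC | intermediate
9 | 8-[5-(2-methoxy-2-oxoethyl)furan-2-yl]octanoic acid | COC(=O)Cc1ccc(CCCCCCCC(=O)O)o1 | intermediate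
10 | decanoic acid | CCCCCCCCCC(=O)O | starting material
11 | 1,3-dioxoisoindolin-2-yl 8-[5-(2-methoxy-2-oxoethyl)furan-2-yl]octanoate (not isolated) | COC(=O)Cc1ccc(CCCCCCCC(=O)ON2C(=O)c3ccccc3C2=O)o1 | intermediate
12 | 1,3-dioxoisoindolin-2-yl decanoate (not isolated) | CCCCCCCCCC(=O)ON1C(=O)c2ccccc2C1=O | intermediate
13 | methyl 2-(5-hexadecylfuran-2-yl)acetate | CCCCCCCCCCCCCCCCc1ccc(CC(=O)OC)o1 | intermediate
14 | 2-(5-hexadecylfuran-2-yl)acetic acid | CCCCCCCCCCCCCCCCc1ccc(CC(=O)O)o1 | target

## Step count and risks

Total step count: 6. Longest linear sequence: 5 (steps 1, 2, 4, 5, 6).

**Step 5.**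
- What may go wrong: statistical homocoupling of both radical partners, premature hydrogen-atom capture by the primary radicals, and partial hydrolysis of the active esters made in the flask could erode the cross-coupling.
- Fallback: it sets out from 9 and comes back at 13. It replaces the radical/radical electrochemical union by a decarboxylative Negishi-type alkyl–alkyl coupling with one radical and one polar partner, so cross-selectivity no longer rests on statistics.
- Acid 9 is activated with N-hydroxyphthalimide and DIC, and 11 is now isolated by filtration through silica.
- Commercial 1-bromononane and magnesium in THF give nonylmagnesium bromide F1, which is transmetalated with ZnCl2 (0.5 equiv) to dinonylzinc F2.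
- NiCl2·glyme with 4,4'-di-tert-butyl-2,2'-bipyridine in THF/DMF at rt should then join 11 and F2 at the same C7'–C8' bond. The methyl ester and the furan tolerate the organozinc.

**Step 4.**
- What may go wrong: oxidative degradation of the electron-rich furan by the peroxide, chain-breaking hydrogen abstraction at the CH2 next to the ring, and a second alkylation at a β-position.
- Fallback: it sets out from 5 and comes back at 9. It replaces the radical C–H substitution by halogenation and palladium-catalysed cross-coupling.
- NBS in DMF at 0 °C should brominate the free α-position to give 8-(5-bromofuran-2-yl)octanoic acid F3, which is used at once.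
- Methyl bromoacetate 6 and activated zinc in THF give bromo(2-methoxy-2-oxoethyl)zinc F4.
- A Reformatsky–Negishi α-heteroarylation (Pd(dba)2, Q-Phos, THF, rt) with excess F4 should deliver 9. One equivalent of F4 is spent on the acid proton.

**Step 2.**
- What may go wrong: over-reduction of the furan ring or its hydrogenolytic opening on the metal surface before the alkene is fully consumed.
- Fallback: it sets out from 4 and comes back at 5. It replaces surface-catalysed hydrogenation by metal-free diimide, generated from p-toluenesulfonyl hydrazide and NaOAc in refluxing DME/water.
- Diimide transfers H2 in a concerted way to the C=C bond only and cannot reduce an aromatic ring. This fallback makes no new compound (F0).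

## Further compounds

F1 | step 5 | nonylmagnesium bromide | CCCCCCCCC[Mg]Br
F2 | step 5 | dinonylzinc | CCCCCCCCC[Zn]CCCCCCCCC
F3 | step 4 | 8-(5-bromofuran-2-yl)octanoic acid | OC(=O)CCCCCCCc1ccc(Br)o1
F4 | step 4 | bromo(2-methoxy-2-oxoethyl)zinc | COC(=O)C[Zn]Br
F0 | step 2 | none | none
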